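**Plan**
- Retrosynthetic cuts, in order: the isovalerate ester C–O; C1–C2 of the quinone ring (carbonyl carbon C1 to the side-chain-bearing C2), with C1 tied back to C4 in a temporary four-membered ring; C3–C4 (vinyllithium + 1,2-dione); the two arene–carbon bonds of the four-membered ring (aryne [2+2]).
- Enabling feature: C1 and C4 sit on the adjacent arene carbons C8a and C4a and are bridged by C2=C3. The quinone ring is therefore the 6π-closure product of the triene C1=C8a–C4a=C4–C3=C2, an o-quinoid ketene that can be stored in a 2-alkenyl-2-hydroxybenzocyclobutenone. The twofold symmetry of the 3,6-dioxygenated benzocyclobutenedione removes every regiochemical question.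
- Forward order: the benzene ring is bought; the four-membered ring comes from the [2+2]; oxidation gives the dione; methyl is exchanged for silyl. The side chain is made separately as an E-vinylstannane and joined by 1,2-addition. The 4→6 ring expansion builds the quinone ring, followed by desilylation and esterification.
- The closed-shell alkenyl version is preferred to the alkynyl (diradical) version, because an aryl σ-radical at C3 would lie 5-exo to the prenyl C=C.
- Stereochemistry: the single (S) centre comes from a CBS reduction of a stannyl enone and is carried as a silyl ether. Its C–O bond is never broken.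

Key step: step 11

Assumption: compounds 1, 2, 10, 13 and 25 are taken as commercial; adduct 19 is carried as a mixture of epimers at its carbinol carbon, which becomes the planar C4 in step 11.

Step 1
Reactants: 1 2-bromo-1,4-dimethoxybenzene; 2 1,1-dimethoxyethene
Product: 5 3,6-dimethoxybenzocyclobutenone (2,5-dimethoxybicyclo[4.2.0]octa-1,3,5-trien-7-one), via 3,6-dimethoxybenzyne 3 (not isolated), via dimethyl ketal 4 (not isolated)
Conditions: NaNH2, 2 (2 equiv), THF, reflux; then aq. HCl, THF, rt
Reagents that add atoms: water, O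
Why: NaNH2 removes the proton flanked by Br and OMe and NaBr is lost, the symmetrical aryne 3 undergoes the known polar [2+2] cycloaddition with the electron-rich ketene acetal (only one regioisomer is possible), and dilute acid hydrolyses ketal 4 to the ketone.

Step 2
Reactants: 5 3,6-dimethoxybenzocyclobutenone
Product: 6 2,2-dibromo-3,6-dimethoxybenzocyclobutenone (8,8-dibromo-2,5-dimethoxybicyclo[4.2.0]octa-1,3,5-trien-7-one)
Conditions: NBS (2.2 equiv), (BzO)2 cat., CCl4 (or PhCF3), reflux
Reagents that add atoms: N-bromosuccinimide, O=C1CCC(=O)N1Br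
Why: Wohl–Ziegler radical bromination acts twice at the only benzylic CH2, which is also alpha to the carbonyl group, while the non-polar medium disfavours ionic bromination of the ring.

Step 3
Reactants: 6 2,2-dibromo-3,6-dimethoxybenzocyclobutenone
Product: 7 3,6-dimethoxybenzocyclobutenedione (2,5-dimethoxybicyclo[4.2.0]octa-1,3,5-triene-7,8-dione)
Conditions: 50% aq. H2SO4, 60–70 °C
Reagents that add atoms: water, O
Why: Acid hydrolysis of the benzylic gem-dibromide is the standard passage from benzocyclobutenones to benzocyclobutenediones, and the aryl methyl ethers survive it.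

Step 4
Reactants: 7 3,6-dimethoxybenzocyclobutenedione
Product: 8 3,6-dihydroxybenzocyclobutenedione
Conditions: BBr3 (3 equiv), CH2Cl2, −78 °C to rt; H2O
Reagents that add atoms: none
Why: Lewis-acid ether cleavage with BBr3 removes both methyl groups while no acid-sensitive function is present, so the difficult late demethylation of naphthazarin ethers next to the prenyl side chain is avoided.

Step 5
Reactants: 8 3,6-dihydroxybenzocyclobutenedione
Product: 9 3,6-bis(tert-butyldimethylsilyloxy)benzocyclobutenedione
Conditions: TBSCl (2.5 equiv), imidazole, DMF, rt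
Reagents that add atoms: tert-butyldimethylsilyl chloride, CC(C)(C)[Si](C)(C)Cl
Why: Standard phenol silylation gives ethers that tolerate organolithium addition at −78 °C and neutral heating and leave under mild fluoride conditions at the end.

Step 6
Reactants: 10 4-methylpent-3-enoic acid
Product: 12 N-methoxy-N,4-dimethylpent-3-enamide (Weinreb amide), via acyl imidazole 11 (not isolated)
Conditions: CDI, CH2Cl2, 0 °C to rt; then MeNH(OMe)·HCl, rt
Reagents that add atoms: N,O-dimethylhydroxylamine hydrochloride, CNOC.Cl
Why: Acyl imidazole formation and aminolysis (Weinreb amide synthesis) run near neutrality, which should leave the β,γ-double bond where it is.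

Step 7
Reactants: 13 (E)-1,2-bis(tributylstannyl)ethene; 12 Weinreb amide
Product: 15 (E)-6-methyl-1-(tributylstannyl)hepta-1,5-dien-3-one, via vinyllithium 14 (not isolated)
Conditions: 13, n-BuLi (0.95 equiv), THF, −78 °C; then 12, −78 °C; aq. NH4Cl
Reagents that add atoms: none
Why: Tin–lithium exchange at one end of 13 gives the E-vinyllithium with retention, and the Weinreb ketone synthesis stops at the chelated tetrahedral adduct, so the skipped enone is released only on the mild quench.

Step 8
Reactants: 15 (E)-6-methyl-1-(tributylstannyl)hepta-1,5-dien-3-one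
Product: 16 (S,E)-6-methyl-1-(tributylstannyl)hepta-1,5-dien-3-ol
Conditions: (R)-Me-CBS (0.2 equiv), catecholborane, PhMe, −78 °C; MeOH, aq. NaOH
Reagents that add atoms: none
Why: In the CBS reduction the catalyst boron binds the carbonyl lone pair anti to the large stannylvinyl group (the prenyl CH2 is the small group) and hydride is delivered to one face, so the (R)-catalyst should give the S alcohol, and catecholborane at −78 °C should not hydroborate either alkene.

Step 9
Reactants: 16 (S,E)-6-methyl-1-(tributylstannyl)hepta-1,5-dien-3-ol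
Product: 17 (S,E)-3-(tert-butyldimethylsilyloxy)-6-methyl-1-(tributylstannyl)hepta-1,5-diene
Conditions: TBSCl, imidazole, DMF, rt
Reagents that add atoms: tert-butyldimethylsilyl chloride, CC(C)(C)[Si](C)(C)Cl
Why: Standard O-silylation masks the acidic proton for the lithiation and turns the oxygen into a poor leaving group for step 11, and the stereocentre is not touched.

Step 10
Reactants: 17 silyl ether vinylstannane; 9 3,6-bis(tert-butyldimethylsilyloxy)benzocyclobutenedione
Product: 19 8-hydroxy-8-[(1E,3S)-3-(tert-butyldimethylsilyloxy)-6-methylhepta-1,5-dien-1-yl]-2,5-bis(tert-butyldimethylsilyloxy)bicyclo[4.2.0]octa-1,3,5-trien-7-one (both epimers at C8), via vinyllithium 18 (not isolated)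
Conditions: 17, n-BuLi, THF, −78 °C; cannulated into 9 (1.2 equiv), THF, −78 °C; aq. NH4Cl at −78 °C
Reagents that add atoms: none
Why: Tin–lithium exchange with retention of E geometry is followed by 1,2-addition to one of the two equivalent strained carbonyl groups, the resulting alkoxide deactivates the neighbouring ketone toward a second addition, and the new carbinol centre is erased in step 11.

Step 11
Reactants: 19 2-alkenyl-2-hydroxybenzocyclobutenone
Product: 23 (S)-5,8-bis(tert-butyldimethylsilyloxy)-2-[1-(tert-butyldimethylsilyloxy)-4-methylpent-3-en-1-yl]naphthalene-1,4-dione (tris-TBS-alkannin), via o-quinoid vinylketene 20 (not isolated), via dienone 21 (not isolated), via naphthalene-1,4-diol 22 (not isolated)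
Conditions: PhMe (0.02 M, degassed), 110 °C; then Ag2O, MgSO4, rt
Reagents that add atoms: none
Why: Heating opens the strained ring of 19 by conrotatory 4π cleavage of the C(=O)–C(OH) bond, which transiently dearomatizes the arene to the o-quinoid vinylketene 20, where the ketene carbon (future C1) and the alkene terminus (future C2) are the ends of the triene C1=C8a–C4a=C4–C3=C2. Disrotatory 6π electrocyclization joins C1 to C2, closes the six-membered quinone ring and restores the benzene ring, enolization of dienone 21 gives diol 22, and Ag2O dehydrogenates 22 to quinone 23. The closest known reaction type is the thermal ring expansion of 4-alkenyl-4-hydroxycyclobutenones and their benzo analogues to hydroquinones and quinones, the alkenyl counterpart of the Moore cyclization. The only new stereocentre, C2 of 21, is erased by enolization, the carbinol carbon of 19 becomes the planar C4 so both epimers converge, and the side-chain centre is a spectator whose C–O bond is not broken. The step needs torquoselectivity (alkenyl group inward, toward the ketene), which the donor hydroxyl group secures by rotating outward, and the E alkene keeps the bulky side chain on the outside of the closing triene. The poor leaving ability of the silyloxy group guards diol 22 against o-quinone methide formation, and the symmetry of the arene half leaves no regiochemical choice.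

Step 12
Reactants: 23 tris-TBS-alkannin
Product: 24 alkannin, (S)-5,8-dihydroxy-2-(1-hydroxy-4-methylpent-3-en-1-yl)naphthalene-1,4-dione
Conditions: HF·pyridine, pyridine, THF, 0 °C to rt (plastic vessel)
Reagents that add atoms: none
Why: Fluoride-driven Si–O cleavage under buffered, weakly acidic conditions frees the two peri phenols and the secondary alcohol without breaking the C–O bond at the stereocentre, and any earlier peri O-to-O silyl shift is harmless because all such isomers give the same naphthazarin.

Step 13
Reactants: 24 alkannin; 25 isovaleric acid (3-methylbutanoic acid)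
Product: 26 isovalerylalkannin
Conditions: 25, DCC, DMAP cat., CH2Cl2, 0 °C to rt
Reagents that add atoms: none
Why: Steglich esterification should act only on the side-chain alcohol, because both phenols are locked in strong hydrogen bonds to the quinone carbonyl groups, and acylation at oxygen retains the S configuration.

**Compound list**
1 | 2-bromo-1,4-dimethoxybenzene | COc1ccc(OC)c(Br)c1 | starting material
2 | 1,1-dimethoxyethene | C=C(OC)OC | starting material
3 | 3,6-dimethoxybenzyne | COC1=CC=C(OC)C#C1 | intermediate
4 | 2,5,7,7-tetramethoxybicyclo[4.2.0]octa-1,3,5-triene | COc1ccc(OC)c2c1CC2(OC)OC | intermediate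
5 | 3,6-dimethoxybenzocyclobutenone | COc1ccc(OC)c2c1CC2=O | intermediate
6 | 2,2-dibromo-3,6-dimethoxybenzocyclobutenone | COc1ccc(OC)c2c1C(Br)(Br)C2=O | intermediate
7 | 3,6-dimethoxybenzocyclobutenedione | COc1ccc(OC)c2c1C(=O)C2=O | intermediate
8 | 3,6-dihydroxybenzocyclobutenedione | Oc1ccc(O)c2c1C(=O)C2=O | intermediate
9 | 3,6-bis(tert-butyldimethylsilyloxy)benzocyclobutenedione | CC(C)(C)[Si](C)(C)Oc1ccc(O[Si](C)(C)C(C)(C)C)c2c1C(=O)C2=O | intermediate
10 | 4-methylpent-3-enoic acid | CC(C)=CCC(=O)O | starting material
11 | 1-(4-methylpent-3-enoyl)imidazole | CC(C)=CCC(=O)n1ccnc1 | intermediate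
12 | N-methoxy-N,4-dimethylpent-3-enamide | CC(C)=CCC(=O)N(C)OC | intermediate
13 | (E)-1,2-bis(tributylstannyl)ethene | CCCC[Sn](CCCC)(CCCC)/C=C/[Sn](CCCC)(CCCC)CCCC | starting material
14 | (E)-2-(tributylstannyl)vinyllithium | [Li]/C=C/[Sn](CCCC)(CCCC)CCCC | intermediate
15 | (E)-6-methyl-1-(tributylstannyl)hepta-1,5-dien-3-one | CC(C)=CCC(=O)/C=C/[Sn](CCCC)(CCCC)CCCC | intermediate
16 | (S,E)-6-methyl-1-(tributylstannyl)hepta-1,5-dien-3-ol | CC(C)=CC[C@H](O)/C=C/[Sn](CCCC)(CCCC)CCCC | intermediate
17 | (S,E)-3-(tert-butyldimethylsilyloxy)-6-methyl-1-(tributylstannyl)hepta-1,5-diene | CC(C)=CC[C@H](O[Si](C)(C)C(C)(C)C)/C=C/[Sn](CCCC)(CCCC)CCCC | intermediate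
18 | (S,E)-3-(tert-butyldimethylsilyloxy)-6-methylhepta-1,5-dien-1-yllithium | CC(C)=CC[C@H](O[Si](C)(C)C(C)(C)C)/C=C/[Li] | intermediate
19 | 8-hydroxy-8-[(1E,3S)-3-(tert-butyldimethylsilyloxy)-6-methylhepta-1,5-dien-1-yl]-2,5-bis(tert-butyldimethylsilyloxy)bicyclo[4.2.0]octa-1,3,5-trien-7-one, both epimers at C8 | CC(C)=CC[C@H](O[Si](C)(C)C(C)(C)C)/C=C/C1(O)C(=O)c2c(O[Si](C)(C)C(C)(C)C)ccc(O[Si](C)(C)C(C)(C)C)c21 | intermediate
20 | o-quinoid vinylketene (ring-opened 19; dienyl group cis to the ketene, hydroxyl group outward) | CC(C)=CC[C@H](O[Si](C)(C)C(C)(C)C)/C=C/C(O)=C1C(O[Si](C)(C)C(C)(C)C)=CC=C(O[Si](C)(C)C(C)(C)C)C1=C=O | intermediate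
21 | 4-hydroxy-2-[(S)-1-(tert-butyldimethylsilyloxy)-4-methylpent-3-en-1-yl]-5,8-bis(tert-butyldimethylsilyloxy)naphthalen-1(2H)-one, C2 undefined | CC(C)=CC[C@H](O[Si](C)(C)C(C)(C)C)C1C=C(O)c2c(O[Si](C)(C)C(C)(C)C)ccc(O[Si](C)(C)C(C)(C)C)c2C1=O | intermediate
22 | (S)-2-[1-(tert-butyldimethylsilyloxy)-4-methylpent-3-en-1-yl]-5,8-bis(tert-butyldimethylsilyloxy)naphthalene-1,4-diol | CC(C)=CC[C@H](O[Si](C)(C)C(C)(C)C)c1cc(O)c2c(O[Si](C)(C)C(C)(C)C)ccc(O[Si](C)(C)C(C)(C)C)c2c1O | intermediate
23 | (S)-5,8-bis(tert-butyldimethylsilyloxy)-2-[1-(tert-butyldimethylsilyloxy)-4-methylpent-3-en-1-yl]naphthalene-1,4-dione | CC(C)=CC[C@H](O[Si](C)(C)C(C)(C)C)C1=CC(=O)c2c(O[Si](C)(C)C(C)(C)C)ccc(O[Si](C)(C)C(C)(C)C)c2C1=O | intermediate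
24 | alkannin | CC(C)=CC[C@H](O)C1=CC(=O)c2c(O)ccc(O)c2C1=O | intermediate
25 | isovaleric acid | CC(C)CC(=O)O | starting material
26 | isovalerylalkannin | CC(C)=CC[C@H](OC(=O)CC(C)C)C1=CC(=O)c2c(O)ccc(O)c2C1=O | target

**Step count**
- Total steps: 13.
- Longest linear sequence: 9 steps (1–5, then 10–13). The side-chain branch (6–9, then 10–13) has 8.

**Steps most likely to fail**

1. Step 11.
- What may go wrong: the hydroxyl group may rotate inward and the ketene may lactonize. Alternatively, the benzylic silyloxy group may be expelled from the electron-rich hydroquinone stage at 110 °C, with loss of configuration.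
- The fallback sets out from 9 (and uses 18) and comes back at 23. It makes the same bond from an o-quinodimethane instead of a ketene.
- Dione 9 would be treated with MeOSiMe3 and catalytic TMSOTf (CH2Cl2, −78 °C, Noyori ketalization) to give the monoketal 8,8-dimethoxy-2,5-bis(tert-butyldimethylsilyloxy)bicyclo[4.2.0]octa-1,3,5-trien-7-one F1.
- Addition of 18 at −78 °C should give the alkenylbenzocyclobutenol F2.
- Carbinols of this kind open at lower temperature (PhMe, 60–80 °C). The 6π closure joins the ketal carbon to the alkene terminus, and loss of methanol should give the 4-methoxy-1-naphthol F3. Here the oxygen next to the side chain is capped as a methyl ether and no ketene occurs.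
- Oxidative demethylation with PhI(OAc)2 in aqueous MeCN at 0 °C should then give 23.

2. Step 10.
- What may go wrong: a second addition to the remaining ketone, or cleavage of the strained ring by the alkoxide before the quench.
- The fallback sets out from 12 and 9 and comes back at 23. No carbanion meets the dione; the quinone ring is made by cobalt-mediated insertion of an alkyne into the C(O)–C(O) bond.
- Amide 12 with lithium (trimethylsilyl)acetylide (THF, −78 °C) should give the ynone 6-methyl-1-(trimethylsilyl)hept-5-en-1-yn-3-one F4.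
- Noyori transfer hydrogenation (RuCl[(S,S)-TsDPEN](p-cymene), i-PrOH, rt) should give the (S)-propargylic alcohol F5.
- K2CO3 in MeOH should give the terminal alkynol (S)-6-methylhept-5-en-1-yn-3-ol F6, and TBSCl with imidazole its silyl ether F7.
- Dione 9 with ClCo(PPh3)3 (PhCl, rt to 50 °C) should undergo oxidative addition to give the phthaloylcobalt complex F8.
- Heating F8 with F7 and AgBF4 in MeCN at 80 °C should give 23 by alkyne insertion and reductive elimination.

3. Step 12.
- What may go wrong: the hindered secondary silyl ether may cleave slowly. Long exposure to HF could then cause acid-induced cyclization of the freed alcohol onto the prenyl double bond, or ionization at the stereocentre.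
- The fallback sets out from 16 and 9 and comes back at 26. The secondary alcohol is never silylated.
- Alcohol 16 with two equivalents of n-BuLi (THF, −78 °C) should give the O,C-dilithio species F9, which is added to 9 to give the diol F10.
- Thermolysis and Ag2O oxidation as in step 11 should give 5,8-bis-O-TBS-alkannin F11.
- Steglich esterification with 25 should give 5,8-bis-O-TBS-isovalerylalkannin F12.
- The two aryl silyl ethers peri to the quinone carbonyl groups should leave quickly with Et3N·3HF (THF, 0 °C) to give 26.

**Further compounds**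
F1 | step 11 | 8,8-dimethoxy-2,5-bis(tert-butyldimethylsilyloxy)bicyclo[4.2.0]octa-1,3,5-trien-7-one | COC1(OC)C(=O)c2c(O[Si](C)(C)C(C)(C)C)ccc(O[Si](C)(C)C(C)(C)C)c21
F2 | step 11 | 7-[(1E,3S)-3-(tert-butyldimethylsilyloxy)-6-methylhepta-1,5-dien-1-yl]-8,8-dimethoxy-2,5-bis(tert-butyldimethylsilyloxy)bicyclo[4.2.0]octa-1,3,5-trien-7-ol, both epimers at C7 | CC(C)=CC[C@H](O[Si](C)(C)C(C)(C)C)/C=C/C1(O)c2c(O[Si](C)(C)C(C)(C)C)ccc(O[Si](C)(C)C(C)(C)C)c2C1(OC)OC
F3 | step 11 | (S)-4-methoxy-3-[1-(tert-butyldimethylsilyloxy)-4-methylpent-3-en-1-yl]-5,8-bis(tert-butyldimethylsilyloxy)naphthalen-1-ol | CC(C)=CC[C@H](O[Si](C)(C)C(C)(C)C)c1cc(O)c2c(O[Si](C)(C)C(C)(C)C)ccc(O[Si](C)(C)C(C)(C)C)c2c1OC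
F4 | step 10 | 6-methyl-1-(trimethylsilyl)hept-5-en-1-yn-3-one | CC(C)=CCC(=O)C#C[Si](C)(C)C
F5 | step 10 | (S)-6-methyl-1-(trimethylsilyl)hept-5-en-1-yn-3-ol | CC(C)=CC[C@H](O)C#C[Si](C)(C)C
F6 | step 10 | (S)-6-methylhept-5-en-1-yn-3-ol | CC(C)=CC[C@H](O)C#C
F7 | step 10 | (S)-3-(tert-butyldimethylsilyloxy)-6-methylhept-5-en-1-yne | CC(C)=CC[C@H](O[Si](C)(C)C(C)(C)C)C#C
F8 | step 10 | chloro[3,6-bis(tert-butyldimethylsilyloxy)phthaloyl]bis(triphenylphosphine)cobalt(III) | O=C1c2c(O[Si](C)(C)C(C)(C)C)ccc(O[Si](C)(C)C(C)(C)C)c2C(=O)[Co-2]1(Cl)([P+](c1ccccc1)(c1ccccc1)c1ccccc1)[P+](c1ccccc1)(c1ccccc1)c1ccccc1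
F9 | step 12 | lithium (S,E)-1-lithio-6-methylhepta-1,5-dien-3-olate | CC(C)=CC[C@H](O[Li])/C=C/[Li]
F10 | step 12 | 8-hydroxy-8-[(1E,3S)-3-hydroxy-6-methylhepta-1,5-dien-1-yl]-2,5-bis(tert-butyldimethylsilyloxy)bicyclo[4.2.0]octa-1,3,5-trien-7-one, both epimers at C8 | CC(C)=CC[C@H](O)/C=C/C1(O)C(=O)c2c(O[Si](C)(C)C(C)(C)C)ccc(O[Si](C)(C)C(C)(C)C)c21
F11 | step 12 | (S)-5,8-bis(tert-butyldimethylsilyloxy)-2-(1-hydroxy-4-methylpent-3-en-1-yl)naphthalene-1,4-dione | CC(C)=CC[C@H](O)C1=CC(=O)c2c(O[Si](C)(C)C(C)(C)C)ccc(O[Si](C)(C)C(C)(C)C)c2C1=O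
F12 | step 12 | (S)-1-[5,8-bis(tert-butyldimethylsilyloxy)-1,4-dioxo-1,4-dihydronaphthalen-2-yl]-4-methylpent-3-en-1-yl 3-methylbutanoate | CC(C)=CC[C@H](OC(=O)CC(C)C)C1=CC(=O)c2c(O[Si](C)(C)C(C)(C)C)ccc(O[Si](C)(C)C(C)(C)C)c2C1=O
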